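**Retrosynthetic overview**
1. The target is cut at the ester into (E)-3-hydroxycinnamic acid (phenol carried as a silyl ether) and eudesmane-4β,6β-diol. The diol comes from the 6-ketone by α-face hydride delivery, and the ketone from the 7-en-6-one by hydrogenation.
2. The strategy rests on ring B, where the C6 oxygen sits directly beside the isopropyl-bearing C7. Ring B is therefore opened at C7–C8 to a ring A keto aldehyde (isovaleryl on C5, CH2CHO on C10, tertiary carbinol at C4) that recloses by intramolecular aldol condensation.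
3. The keto aldehyde comes from a C10 1-silylvinyl group (hydroboration–oxidation, then loss of silicon next to the aldehyde) and a C6 carbinol. The C4 carbinol comes from methyllithium addition to the ring A ketone.
4. Ring A comes from asymmetric conjugate addition of a 1-(trimethylsilyl)vinyl alane to 3-methylcyclohex-2-enone, followed by aldol addition of isovaleraldehyde at C5. The silicon is kept so that the alkenyl group is much larger than methyl and relays C10 to C5 to C4.
5. Ring order: ring A is the starting enone; ring B is the only ring formed, in the key step.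

Key step: step 6

Remarks on the chemistry (assumptions):
- Eudesmane numbering is used throughout (ring A = C1–C5 and C10; ring B = C5–C10). The target is read as (1R,2S,4aR,8S,8aS), that is 4β-OH, 5α-H, 6β-O-acyl, 7β-isopropyl, 10β-methyl.
- The C6 carbinol centre (compounds 8–12) and the C9 silyl-bearing centre (compounds 11–13) are carried as epimer mixtures, because both are destroyed before or in step 6.
- L is a chiral sulfonate-bearing N-heterocyclic carbene precursor of the 4,5-diphenylimidazolinium type. The antipode that gives (S)-C10 is used.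

**Route**

Step 1
Reactants: 1 3-methylcyclohex-2-en-1-one; 2 ethynyltrimethylsilane
Product: 5 (S)-trimethyl({3-methyl-3-[1-(trimethylsilyl)ethenyl]cyclohex-1-en-1-yl}oxy)silane, via silylvinyl alane 3 (not isolated), via aluminium enolate 4 (not isolated)
Conditions: 2, i-Bu2AlH, hexanes, 55 °C; then 1, Cu(OTf)2 (5 mol %), L–Ag (2.5 mol %, from L and Ag2O), THF, −78 → −15 °C; then Me3SiOTf, −78 → 0 °C
Reagents that add atoms: trimethylsilyl trifluoromethanesulfonate, C[Si](C)(C)OS(=O)(=O)C(F)(F)F
Why: α-Hydroalumination of the silylalkyne gives the 1-silylvinyl alane, whose NHC–copper-catalysed asymmetric conjugate addition to the β-methyl enone should set the quaternary C10 (S) by ligand control of the enone face, and O-silylation of the aluminium enolate fixes the C4=C5 enolate regiochemistry.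

Step 2
Reactants: 5 enol silane; 6 3-methylbutanal (isovaleraldehyde)
Product: 9 (2S,3S)-3-methyl-2-[3-methyl-1-(trimethylsilyloxy)butyl]-3-[1-(trimethylsilyl)ethenyl]cyclohexan-1-one (C6 epimers), via lithium enolate 7 (not isolated), via lithium aldolate 8 (not isolated)
Conditions: MeLi, THF, 0 °C; 6, −78 °C; then Me3SiCl, −78 → 0 °C
Reagents that add atoms: chlorotrimethylsilane, C[Si](C)(C)Cl
Why: Regiospecific lithium enolate generation from the enol silane and aldol addition; the aldehyde should approach C5 anti to the 1-(trimethylsilyl)ethenyl group, which is far larger than methyl, so the new chain is cis to the C10 methyl (C5 S), and silylation of the aldolate blocks retro-aldol reversal.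

Step 3
Reactants: 9 silyloxy ketone
Product: 10 (1S,2S,3S)-1,3-dimethyl-2-[3-methyl-1-(trimethylsilyloxy)butyl]-3-[1-(trimethylsilyl)ethenyl]cyclohexan-1-ol
Conditions: MeLi, CeCl3, THF, −78 °C
Reagents that add atoms: methyllithium, [Li]C
Why: Organocerium 1,2-addition to a hindered, enolisable ketone; in the chair with the C5 chain and the silylvinyl group equatorial the C10 methyl is axial and screens the β face, so methyl should enter equatorially from the α face and give the axial 4β-hydroxyl (C4 S).

Step 4
Reactants: 10 tertiary alcohol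
Product: 12 (1S,2S,3S)-2-(1-hydroxy-3-methylbutyl)-3-[2-hydroxy-1-(trimethylsilyl)ethyl]-1,3-dimethylcyclohexan-1-ol (C6 and C9 epimers), via alkylborane 11 (not isolated)
Conditions: BH3·THF, THF, 0 °C → rt; then NaOH, H2O2, MeOH/H2O, 0 °C → rt
Reagents that add atoms: hydrogen peroxide, OO
Why: Hydroboration–oxidation of a 1,1-disubstituted vinylsilane places boron and then oxygen on the terminal carbon C8 (anti-Markovnikov, sterically enforced), and the alkaline work-up hydrolyses the trimethylsilyl ether.

Step 5
Reactants: 12 triol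
Product: 14 2-[(1R,2R,3S)-3-hydroxy-1,3-dimethyl-2-(3-methylbutanoyl)cyclohexyl]acetaldehyde, via α-silyl keto aldehyde 13 (not isolated)
Conditions: (COCl)2, DMSO, CH2Cl2, −78 °C; Et3N, −78 → 0 °C; then Bu4NF, AcOH, THF, 0 °C
Reagents that add atoms: none
Why: Swern oxidation activates both carbinols at −78 °C before base is added, so the C6 and C8 alcohols are oxidised together without lactol formation while the tertiary C4 hydroxyl cannot react, and buffered fluoride then cleaves the silicon–carbon bond α to the aldehyde (protodesilylation of an α-silyl carbonyl compound), which also erases the C9 centre.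

Step 6
Reactants: 14 ring A keto aldehyde
Product: 16 (4aR,8S,8aR)-8-hydroxy-4a,8-dimethyl-2-(propan-2-yl)-4a,5,6,7,8,8a-hexahydronaphthalen-1(4H)-one (4β-hydroxyeudesm-7-en-6-one), via ketol 15 (not isolated)
Conditions: piperidine (0.3 equiv), AcOH (0.3 equiv), toluene, 60 °C
Reagents that add atoms: none
Why: Piperidinium acetate converts the C8 aldehyde into its iminium ion and promotes enolisation of the C6 ketone towards C7; the enol adds to C8 and loss of water (or piperidine) from the adduct gives the conjugated C7=C8 enone, an intramolecular aldol (Mannich-type) condensation of the kind used to make 2-alkylcyclohex-2-enones from δ-keto aldehydes. Ring B (C5–C6–C7–C8–C9–C10) closes in the 6-(enolendo)-exo-trig mode. No stereocentre is created, since C7 and C8 become sp2, and C5, which is α to the C6 carbonyl, stays in or equilibrates to the trans-fused arrangement with its bonds to C4 and C6 equatorial. The step needs regioselectivity for the C7 enol over the C5 enol, and cyclisation must outrun retro-aldol cleavage or dehydration at the C4 carbinol. Ring size secures the first, because attack from C5 or from the aldehyde α-carbon C9 would give four-membered rings, and the weakly acidic, nearly neutral medium secures the second, because no alkoxide is formed at C4.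

Step 7
Reactants: 16 enone
Product: 17 (2S,4aR,8S,8aR)-8-hydroxy-4a,8-dimethyl-2-(propan-2-yl)octahydronaphthalen-1(2H)-one (4β-hydroxyeudesman-6-one)
Conditions: H2 (1 atm), 10% Pd/C, EtOAc, rt
Reagents that add atoms: none
Why: Heterogeneous hydrogenation should add hydrogen to C7=C8 from the α face, away from the axial C10 methyl, which sets C7 with the isopropyl group β and equatorial; as C7 is α to the ketone this is also the thermodynamically preferred epimer.

Step 8
Reactants: 17 saturated ketone
Product: 18 (1R,2S,4aR,8S,8aS)-4a,8-dimethyl-2-(propan-2-yl)decahydronaphthalene-1,8-diol (eudesmane-4β,6β-diol)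
Conditions: NaBH4, MeOH, 0 °C
Reagents that add atoms: none
Why: Hydride reduction of a hindered cyclohexanone; the β face of C6 is screened by the syn-axial C10 methyl and C4 hydroxyl, so borohydride should enter from the α (equatorial) side and set the axial 6β-alcohol.

Step 9
Reactants: 19 (E)-3-(3-hydroxyphenyl)prop-2-enoic acid
Product: 21 (E)-3-[3-(tert-butyldimethylsilyloxy)phenyl]prop-2-enoic acid, via bis-silyl derivative 20 (not isolated)
Conditions: t-BuMe2SiCl, imidazole, DMF, rt; then AcOH, THF/H2O, rt
Reagents that add atoms: tert-butyldimethylsilyl chloride, CC(C)(C)[Si](C)(C)Cl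
Why: Silylation of both phenol and acid followed by selective hydrolysis of the labile silyl ester, a standard protection of hydroxycinnamic acids.

Step 10
Reactants: 18 diol; 21 silyl-protected cinnamic acid
Product: 23 (1R,2S,4aR,8S,8aS)-8-hydroxy-4a,8-dimethyl-2-(propan-2-yl)decahydronaphthalen-1-yl (E)-3-[3-(tert-butyldimethylsilyloxy)phenyl]prop-2-enoate, via acid chloride 22 (not isolated)
Conditions: 21, (COCl)2, DMF (cat.), CH2Cl2, 0 °C → rt; then 18, DMAP, Et3N, toluene, 60 °C
Reagents that add atoms: none
Why: Acylation of a secondary alcohol by an acyl chloride under DMAP nucleophilic catalysis; the tertiary C4 hydroxyl is too hindered to compete and the phenol is masked.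

Step 11
Reactants: 23 silyl-protected ester
Product: 24 (1R,2S,4aR,8S,8aS)-8-hydroxy-4a,8-dimethyl-2-(propan-2-yl)decahydronaphthalen-1-yl (E)-3-(3-hydroxyphenyl)prop-2-enoate (target)
Conditions: Bu4NF, AcOH, THF, 0 °C
Reagents that add atoms: none
Why: Fluoride cleavage of an aryl silyl ether, buffered with acetic acid so that the cinnamate ester is left alone.

**Compound list**
1 | 3-methylcyclohex-2-en-1-one | CC1=CC(=O)CCC1 | starting material
2 | ethynyltrimethylsilane | C#C[Si](C)(C)C | starting material
3 | diisobutyl[1-(trimethylsilyl)ethenyl]aluminium (formed in situ) | C=C([Si](C)(C)C)[Al](CC(C)C)CC(C)C | intermediate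
4 | diisobutylaluminium enolate of (S)-3-methyl-3-[1-(trimethylsilyl)ethenyl]cyclohexanone, enolate C4=C5 (formed in situ) | C=C([Si](C)(C)C)[C@@]1(C)CCCC(O[Al](CC(C)C)CC(C)C)=C1 | intermediate
5 | (S)-trimethyl({3-methyl-3-[1-(trimethylsilyl)ethenyl]cyclohex-1-en-1-yl}oxy)silane | C=C([Si](C)(C)C)[C@@]1(C)CCCC(O[Si](C)(C)C)=C1 | intermediate
6 | 3-methylbutanal (isovaleraldehyde) | CC(C)CC=O | starting material
7 | lithium enolate corresponding to 5 (formed in situ) | C=C([Si](C)(C)C)[C@@]1(C)CCCC(O[Li])=C1 | intermediate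
8 | lithium alkoxide of (2S,3S)-2-(1-hydroxy-3-methylbutyl)-3-methyl-3-[1-(trimethylsilyl)ethenyl]cyclohexan-1-one, C6 epimers (formed in situ) | C=C([Si](C)(C)C)[C@@]1(C)CCCC(=O)[C@@H]1C(O[Li])CC(C)C | intermediate
9 | (2S,3S)-3-methyl-2-[3-methyl-1-(trimethylsilyloxy)butyl]-3-[1-(trimethylsilyl)ethenyl]cyclohexan-1-one, C5 chain cis to the C10 methyl, C6 epimers | C=C([Si](C)(C)C)[C@@]1(C)CCCC(=O)[C@@H]1C(O[Si](C)(C)C)CC(C)C | intermediate
10 | (1S,2S,3S)-1,3-dimethyl-2-[3-methyl-1-(trimethylsilyloxy)butyl]-3-[1-(trimethylsilyl)ethenyl]cyclohexan-1-ol, 4β-OH cis to the C10 methyl, C6 epimers | C=C([Si](C)(C)C)[C@@]1(C)CCC[C@](C)(O)[C@@H]1C(O[Si](C)(C)C)CC(C)C | intermediate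
11 | C8 monoalkylborane from 10, drawn with the free C4 hydroxyl (formed in situ) | C[Si](C)(C)C(CB)[C@@]1(C)CCC[C@](C)(O)[C@@H]1C(O[Si](C)(C)C)CC(C)C | intermediate
12 | (1S,2S,3S)-2-(1-hydroxy-3-methylbutyl)-3-[2-hydroxy-1-(trimethylsilyl)ethyl]-1,3-dimethylcyclohexan-1-ol, C6 and C9 epimers | C[Si](C)(C)C(CO)[C@@]1(C)CCC[C@](C)(O)[C@@H]1C(O)CC(C)C | intermediate
13 | 2-[(1S,2R,3S)-3-hydroxy-1,3-dimethyl-2-(3-methylbutanoyl)cyclohexyl]-2-(trimethylsilyl)acetaldehyde, C9 epimers (formed in situ) | C[Si](C)(C)C(C=O)[C@@]1(C)CCC[C@](C)(O)[C@@H]1C(=O)CC(C)C | intermediate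
14 | 2-[(1R,2R,3S)-3-hydroxy-1,3-dimethyl-2-(3-methylbutanoyl)cyclohexyl]acetaldehyde (ring A keto aldehyde, key-step precursor) | O=CC[C@@]1(C)CCC[C@](C)(O)[C@@H]1C(=O)CC(C)C | intermediate
15 | 4β,8-dihydroxyeudesman-6-one (aldol adduct, C7 and C8 epimers, formed in situ) | CC(C)C1C(O)C[C@@]2(C)CCC[C@](C)(O)[C@@H]2C1=O | intermediate
16 | (4aR,8S,8aR)-8-hydroxy-4a,8-dimethyl-2-(propan-2-yl)-4a,5,6,7,8,8a-hexahydronaphthalen-1(4H)-one (4β-hydroxyeudesm-7-en-6-one, key-step product) | CC(C)C1=CC[C@@]2(C)CCC[C@](C)(O)[C@@H]2C1=O | intermediate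
17 | (2S,4aR,8S,8aR)-8-hydroxy-4a,8-dimethyl-2-(propan-2-yl)octahydronaphthalen-1(2H)-one | CC(C)[C@@H]1CC[C@@]2(C)CCC[C@](C)(O)[C@@H]2C1=O | intermediate
18 | (1R,2S,4aR,8S,8aS)-4a,8-dimethyl-2-(propan-2-yl)decahydronaphthalene-1,8-diol | CC(C)[C@@H]1CC[C@@]2(C)CCC[C@](C)(O)[C@@H]2[C@@H]1O | intermediate
19 | (E)-3-(3-hydroxyphenyl)prop-2-enoic acid | O=C(O)/C=C/c1cccc(O)c1 | starting material
20 | tert-butyldimethylsilyl (E)-3-[3-(tert-butyldimethylsilyloxy)phenyl]prop-2-enoate (formed in situ) | CC(C)(C)[Si](C)(C)OC(=O)/C=C/c1cccc(O[Si](C)(C)C(C)(C)C)c1 | intermediate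
21 | (E)-3-[3-(tert-butyldimethylsilyloxy)phenyl]prop-2-enoic acid | O=C(O)/C=C/c1cccc(O[Si](C)(C)C(C)(C)C)c1 | intermediate
22 | (E)-3-[3-(tert-butyldimethylsilyloxy)phenyl]prop-2-enoyl chloride (formed in situ) | O=C(Cl)/C=C/c1cccc(O[Si](C)(C)C(C)(C)C)c1 | intermediate
23 | (1R,2S,4aR,8S,8aS)-8-hydroxy-4a,8-dimethyl-2-(propan-2-yl)decahydronaphthalen-1-yl (E)-3-[3-(tert-butyldimethylsilyloxy)phenyl]prop-2-enoate | CC(C)[C@@H]1CC[C@@]2(C)CCC[C@](C)(O)[C@@H]2[C@@H]1OC(=O)/C=C/c1cccc(O[Si](C)(C)C(C)(C)C)c1 | intermediate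
24 | (1R,2S,4aR,8S,8aS)-8-hydroxy-4a,8-dimethyl-2-(propan-2-yl)decahydronaphthalen-1-yl (E)-3-(3-hydroxyphenyl)prop-2-enoate | CC(C)[C@@H]1CC[C@@]2(C)CCC[C@](C)(O)[C@@H]2[C@@H]1OC(=O)/C=C/c1cccc(O)c1 | target

**Step count and risks**
Total steps: 11. Longest linear sequence: 10 (steps 1–8, 10 and 11; step 9 is the side branch).

Steps most likely to fail:

1. Step 6 (key step). The C4 carbinol is β to the C6 ketone, so ring A can open by retro-aldol cleavage of C4–C5 or lose water across C4–C5. The free aldehyde can also condense with a second molecule before the hindered ketone enolises. The fallback sets out from 14 and comes back at 16.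
   - The aldehyde is masked chemoselectively as the dimethyl acetal F1 (HC(OMe)3, PPTS, MeOH).
   - Me3SiOTf and Et3N at −78 °C silylate the C4 hydroxyl and turn the ketone into its C6–C7 enol silane, giving the bis(trimethylsilyl) compound F2.
   - A catalytic amount of Me3SiOTf in CH2Cl2 at −78 °C then brings about an intramolecular Mukaiyama addition of the enol silane to the oxocarbenium ion at C8, closing ring B as the 8-methoxy ketone F3.
   - DBU in toluene at 80 °C eliminates methanol to the silyl-protected enone F4, and Bu4NF/AcOH frees the C4 hydroxyl to give 16.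

2. Step 5. Activation of the C8 hydroxyl next to the C9 silyl group can end in Peterson-type loss of both groups to a vinyl group. If the two carbinols are not oxidised together, the C6 hydroxyl can add to the new aldehyde and be carried on to a lactone. The fallback sets out from 12 and comes back at 14.
   - KH in THF effects a deliberate syn Peterson elimination to the silicon-free vinyl diol F5.
   - Hydroboration with 9-borabicyclo[3.3.1]nonane followed by NaOH/H2O2 gives the triol F6.
   - Swern oxidation of F6, now a plain diol oxidation, gives 14.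

3. Step 10. Acylation of the axial 6β-hydroxyl, which is flanked by the C7 isopropyl group and hydrogen-bonded to the syn-axial C4 hydroxyl, may stall. Forcing it risks loss of the aryl silyl ether and self-reaction of the cinnamoyl chloride. The fallback sets out from 18 and comes back at 23.
   - The smaller diethylphosphonoacetic acid is coupled to the 6β-hydroxyl (DCC, DMAP, CH2Cl2) to give the phosphonoacetate F7.
   - Horner–Wadsworth–Emmons olefination of F7 with 3-(tert-butyldimethylsilyloxy)benzaldehyde (LiCl, DBU, MeCN) builds the E-cinnamate and gives 23.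

**Further compounds**
F1 | step 6 | (1S,2R,3R)-2-(3-methylbutanoyl)-3-(2,2-dimethoxyethyl)-1,3-dimethylcyclohexan-1-ol (dimethyl acetal of 14) | COC(OC)C[C@@]1(C)CCC[C@](C)(O)[C@@H]1C(=O)CC(C)C
F2 | step 6 | C4 trimethylsilyl ether and C6–C7 trimethylsilyl enol ether of F1 | COC(OC)C[C@@]1(C)CCC[C@](C)(O[Si](C)(C)C)[C@@H]1C(O[Si](C)(C)C)=CC(C)C
F3 | step 6 | 8-methoxy-4β-(trimethylsilyloxy)eudesman-6-one (C7 and C8 epimers) | CC(C)C1C(OC)C[C@@]2(C)CCC[C@](C)(O[Si](C)(C)C)[C@@H]2C1=O
F4 | step 6 | 4β-(trimethylsilyloxy)eudesm-7-en-6-one | CC(C)C1=CC[C@@]2(C)CCC[C@](C)(O[Si](C)(C)C)[C@@H]2C1=O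
F5 | step 5 | (1S,2S,3R)-3-ethenyl-2-(1-hydroxy-3-methylbutyl)-1,3-dimethylcyclohexan-1-ol (C6 epimers) | C=C[C@@]1(C)CCC[C@](C)(O)[C@@H]1C(O)CC(C)C
F6 | step 5 | (1S,2S,3R)-3-(2-hydroxyethyl)-2-(1-hydroxy-3-methylbutyl)-1,3-dimethylcyclohexan-1-ol (C6 epimers) | OCC[C@@]1(C)CCC[C@](C)(O)[C@@H]1C(O)CC(C)C
F7 | step 10 | (1R,2S,4aR,8S,8aS)-8-hydroxy-4a,8-dimethyl-2-(propan-2-yl)decahydronaphthalen-1-yl 2-(diethoxyphosphoryl)acetate | CC(C)[C@@H]1CC[C@@]2(C)CCC[C@](C)(O)[C@@H]2[C@@H]1OC(=O)CP(=O)(OCC)OCC
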